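The route rests on cutting two bonds at the former C2=C3 double bond of a simple benzofuran: C2–ring A and C3–C9. Because the target carries ring A on C2 and the one-carbon arm C9 on C3 in a trans arrangement on the furan ring fused to ring B, both groups can be added across that bond at once. A lithiated benzofuran acetal, a ring-A aryl pinacol boronate and allyl acetate are merged by a palladium-catalysed dearomative 1,2-boronate shift that sets C2 and C3; the allyl group is later trimmed to C9–OH. The precursor is 2-(7-methoxybenzofuran-5-yl)-1,3-dioxolane, whose acetal afterwards supplies the aldehyde for an Evans syn-aldol that adds C7′–C9′ and ring C.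

Key step: step 5

Remarks on the chemistry
- Atom labels: benzofuran numbering for the bicycle (O1, C2, C3, C5, C7); C9 is the carbon on C3 that ends as CH2OH; C7′, C8′ and C9′ are the carbinol carbon, the ring-C-bearing carbon and the CH2OH carbon of the chain on C5. Ring A is the aryl group on C2, ring B the benzo ring, ring C the aryl group on C8′.
- Structure check: the target is (2S,3R) in the core (ring A and C9 trans) and (1S,2R) in the propane-1,3-diol chain, a syn relationship, which is what the (S)-4-benzyl auxiliary gives in a syn-aldol.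
- The BINAP antipode in step 5 is the one that gives the configuration drawn; the sense of induction on the oxygen heterocycle must be confirmed in the first run.
- A free C9 hydroxyl would protonate the boron enolate of step 12, so it is acetylated in step 9; LiBH4 removes the acetate together with the auxiliary in step 13.
- The boronate is made in one step from the commercial boronic acid.

Step 1
Reactants: 1 5-iodovanillin; 2 ethynyltrimethylsilane
Product: 4 7-methoxy-2-(trimethylsilyl)-1-benzofuran-5-carbaldehyde, via alkynylphenol 3 (not isolated)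
Conditions: Pd(PPh3)2Cl2 (3 mol%), CuI (6 mol%), Et3N, DMF, 60 °C
Reagents that add atoms: none
Why: Sonogashira coupling of the aryl iodide is followed, under the same copper/amine conditions, by 5-endo-dig attack of the ortho phenoxide on the alkyne (tandem coupling–cycloisomerisation), a standard entry to 2-silylbenzofurans from ortho-iodophenols.

Step 2
Reactants: 4 7-methoxy-2-(trimethylsilyl)-1-benzofuran-5-carbaldehyde
Product: 5 7-methoxy-1-benzofuran-5-carbaldehyde
Conditions: TBAF (1.1 equiv), THF, 0 °C to rt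
Reagents that add atoms: none
Why: Fluoride-induced protodesilylation of the activated furan C2–Si bond frees C2–H and leaves the aldehyde untouched.

Step 3
Reactants: 5 7-methoxy-1-benzofuran-5-carbaldehyde
Product: 6 2-(7-methoxy-1-benzofuran-5-yl)-1,3-dioxolane
Conditions: HOCH2CH2OH, p-TsOH·H2O (cat.), toluene, reflux, Dean–Stark
Reagents that add atoms: ethylene glycol, OCCO
Why: Acid-catalysed acetalisation with azeotropic removal of water masks the aldehyde against n-BuLi and is routine for aryl aldehydes.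

Step 4
Reactants: 7 [4-(benzyloxy)-3-methoxyphenyl]boronic acid
Product: 8 2-[4-(benzyloxy)-3-methoxyphenyl]-4,4,5,5-tetramethyl-1,3,2-dioxaborolane
Conditions: pinacol, MgSO4, CH2Cl2, rt
Reagents that add atoms: pinacol, CC(C)(O)C(C)(C)O
Why: Condensation of the boronic acid with pinacol under dehydrating conditions (boronic ester formation) gives the ester needed for a well-defined tetracoordinate boronate in the next step.

Step 5
Reactants: 6 2-(7-methoxy-1-benzofuran-5-yl)-1,3-dioxolane; 8 2-[4-(benzyloxy)-3-methoxyphenyl]-4,4,5,5-tetramethyl-1,3,2-dioxaborolane; 9 allyl acetate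
Product: 12 2-[(2S,3S)-3-allyl-2-[4-(benzyloxy)-3-methoxyphenyl]-5-(1,3-dioxolan-2-yl)-7-methoxy-2,3-dihydro-1-benzofuran-2-yl]-4,4,5,5-tetramethyl-1,3,2-dioxaborolane, via 2-lithiobenzofuran 10 (not isolated), via lithium boronate complex 11 (not isolated)
Conditions: n-BuLi, THF, −78 °C; 8, −78 to 0 °C; Pd2(dba)3 (2.5 mol%), BINAP (6 mol%, one enantiomer, chosen to give 12), allyl acetate, THF, 0 °C to rt
Reagents that add atoms: none
Why: Proposed new method: deprotonation at C2 and addition of the lithiobenzofuran to the boron of 8 gives a tetracoordinate boronate whose C2=C3 bond is an electron-rich π-nucleophile; attack of C3 on the cationic (BINAP)Pd(π-allyl) complex, formed by ionisation of allyl acetate at zerovalent palladium, is coupled to an anti 1,2-shift of the aryl group from boron to C2, so that C3–allyl and C2–ring A form together and the furan is dearomatised. The closest known reaction type is the palladium-catalysed enantioselective allylation of indol-2-yl boronate complexes with 1,2-boronate migration, which gives 2-boryl-3-allylindolines; a benzofuran is a weaker π-donor and has not been shown in this role. No ring is closed. C3 is set by the chiral bisphosphine on the allylpalladium electrophile (attack on the C3 Si face is required), and C2 follows from the stereospecific anti relationship of migrating aryl group and incoming allyl group, which leaves boron cis to the allyl group. The step needs aryl migration rather than pinacol-oxygen migration or direct aryl transfer to palladium, which the electron-rich aryl group and the poorly migrating pinacolate favour; lithiation at C2 rather than at C6 is secured by the much higher kinetic acidity of the furan C2–H at −78 °C.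

Step 6
Reactants: 12 the C2 boronic ester from step 5
Product: 13 (2S,3S)-3-allyl-2-[4-(benzyloxy)-3-methoxyphenyl]-5-(1,3-dioxolan-2-yl)-7-methoxy-2,3-dihydro-1-benzofuran
Conditions: TBAF·3H2O (2 equiv), toluene, 45 °C
Reagents that add atoms: none
Why: Fluoride-promoted protodeboronation of a tertiary benzylic boronic ester goes through the fluoroboronate with front-side protonation by water, so hydrogen takes the place of boron with retention and ring A stays trans to the allyl group.

Step 7
Reactants: 13 the trans 3-allyl dihydrobenzofuran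
Product: 14 (2S,3S)-2-[4-(benzyloxy)-3-methoxyphenyl]-5-(1,3-dioxolan-2-yl)-7-methoxy-3-[(E)-prop-1-en-1-yl]-2,3-dihydro-1-benzofuran
Conditions: Pd(dba)2 (2 mol%), P(t-Bu)3 (2 mol%), i-PrCOCl (2 mol%), toluene, 80 °C
Reagents that add atoms: none
Why: A bulky palladium hydride formed in the flask moves the terminal double bond by one position through insertion and β-hydride elimination (alkene isomerisation), while a second migration towards the hindered, branched C3 is disfavoured; any Z isomer is harmless because the alkene is cleaved next.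

Step 8
Reactants: 14 the 3-propenyl dihydrobenzofuran
Product: 16 [(2S,3R)-2-[4-(benzyloxy)-3-methoxyphenyl]-5-(1,3-dioxolan-2-yl)-7-methoxy-2,3-dihydro-1-benzofuran-3-yl]methanol, via C3 carbaldehyde 15 (not isolated)
Conditions: O3, CH2Cl2/MeOH, −78 °C (Sudan red 7B end point); NaBH4, −78 to 0 °C
Reagents that add atoms: ozone, [O-][O+]=O
Why: Ozonolysis with reductive work-up cleaves the disubstituted alkene much faster than ozone attacks the alkoxyarenes when the end point is read from a dye, and cold in-flask borohydride reduction converts the C3 aldehyde to C9–OH before it can epimerise or open the ring by β-elimination of the phenoxide.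

Step 9
Reactants: 16 the C9 alcohol
Product: 17 [(2S,3R)-2-[4-(benzyloxy)-3-methoxyphenyl]-5-(1,3-dioxolan-2-yl)-7-methoxy-2,3-dihydro-1-benzofuran-3-yl]methyl acetate
Conditions: Ac2O, pyridine, DMAP (cat.), CH2Cl2, 0 °C to rt
Reagents that add atoms: acetic anhydride, CC(=O)OC(C)=O
Why: DMAP-catalysed acetylation masks the primary C9 hydroxyl as an ester that tolerates the aldol conditions and is later removed by LiBH4 without a separate step.

Step 10
Reactants: 17 the C9 acetate
Product: 18 [(2S,3R)-2-[4-(benzyloxy)-3-methoxyphenyl]-5-formyl-7-methoxy-2,3-dihydro-1-benzofuran-3-yl]methyl acetate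
Conditions: 0.5 M HCl (aq), THF, rt
Reagents that add atoms: water, O
Why: Dilute aqueous acid hydrolyses the aryl dioxolane (acetal hydrolysis) far faster than it affects the primary acetate, the benzyl ether or the cyclic benzylic ether.

Step 11
Reactants: 19 [4-(benzyloxy)-3-methoxyphenyl]acetic acid; 20 (S)-4-benzyl-1,3-oxazolidin-2-one
Product: 22 (4S)-4-benzyl-3-{[4-(benzyloxy)-3-methoxyphenyl]acetyl}-1,3-oxazolidin-2-one, via mixed pivalic anhydride 21 (not isolated)
Conditions: PivCl, Et3N, THF, −20 °C; 20, LiCl, −20 °C to rt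
Reagents that add atoms: none
Why: N-acylation of the oxazolidinone through the mixed pivalic anhydride with LiCl/Et3N activation is the standard mild method and avoids the ketene-prone arylacetyl chloride.

Step 12
Reactants: 22 the N-arylacetyl oxazolidinone; 18 the C5 aldehyde
Product: 24 [(2S,3R)-5-{(1S,2S)-3-[(4S)-4-benzyl-2-oxo-1,3-oxazolidin-3-yl]-2-[4-(benzyloxy)-3-methoxyphenyl]-1-hydroxy-3-oxopropyl}-2-[4-(benzyloxy)-3-methoxyphenyl]-7-methoxy-2,3-dihydro-1-benzofuran-3-yl]methyl acetate, via boron Z-enolate 23 (not isolated)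
Conditions: Bu2BOTf, i-Pr2NEt, CH2Cl2, 0 °C; 18, −78 to 0 °C; pH 7 buffer, MeOH, H2O2, 0 °C
Reagents that add atoms: none
Why: In this Evans syn-aldol, soft enolisation gives the Z boron enolate, which reacts through a closed Zimmerman–Traxler chair with the auxiliary carbonyl turned away from the enolate oxygen, so the aldehyde is taken up on the face opposite the benzyl group and the (S)-auxiliary sets C7′ and C8′ syn, as (1S,2S) in the adduct, independently of the remote ring stereocentres.

Step 13
Reactants: 24 the aldol adduct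
Product: 25 (1S,2R)-2-[4-(benzyloxy)-3-methoxyphenyl]-1-[(2S,3R)-2-[4-(benzyloxy)-3-methoxyphenyl]-3-(hydroxymethyl)-7-methoxy-2,3-dihydro-1-benzofuran-5-yl]propane-1,3-diol
Conditions: LiBH4, MeOH, THF, 0 °C to rt
Reagents that add atoms: none
Why: LiBH4 with methanol reduces the imide carbonyl to C9′–OH with release of the auxiliary (reductive cleavage) and also reduces the acetate, at a temperature where retro-aldol and epimerisation of the α-aryl centre should not compete.

Step 14
Reactants: 25 the bis(benzyl ether) triol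
Product: 26 (1S,2R)-2-(4-hydroxy-3-methoxyphenyl)-1-[(2S,3R)-2-(4-hydroxy-3-methoxyphenyl)-3-(hydroxymethyl)-7-methoxy-2,3-dihydro-1-benzofuran-5-yl]propane-1,3-diol
Conditions: H2 (1 atm), Pd/C, EtOAc/MeOH, rt
Reagents that add atoms: none
Why: Hydrogenolysis of the two aryl benzyl ethers over Pd/C at one atmosphere in a neutral solvent is much faster than cleavage of the C7′ benzylic alcohol or of the ring C2–O1 bond, so both phenols should be freed if the reaction is stopped at full conversion.

Compound list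
1 | 5-iodovanillin (4-hydroxy-3-iodo-5-methoxybenzaldehyde) | COc1cc(C=O)cc(I)c1O | starting material
2 | ethynyltrimethylsilane | C#C[Si](C)(C)C | starting material
3 | 4-hydroxy-3-methoxy-5-[(trimethylsilyl)ethynyl]benzaldehyde | COc1cc(C=O)cc(C#C[Si](C)(C)C)c1O | intermediate (not isolated)
4 | 7-methoxy-2-(trimethylsilyl)-1-benzofuran-5-carbaldehyde | COc1cc(C=O)cc2cc([Si](C)(C)C)oc12 | intermediate
5 | 7-methoxy-1-benzofuran-5-carbaldehyde | COc1cc(C=O)cc2ccoc12 | intermediate
6 | 2-(7-methoxy-1-benzofuran-5-yl)-1,3-dioxolane | COc1cc(C2OCCO2)cc2ccoc12 | intermediate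
7 | [4-(benzyloxy)-3-methoxyphenyl]boronic acid | COc1cc(B(O)O)ccc1OCc1ccccc1 | starting material
8 | 2-[4-(benzyloxy)-3-methoxyphenyl]-4,4,5,5-tetramethyl-1,3,2-dioxaborolane | COc1cc(B2OC(C)(C)C(C)(C)O2)ccc1OCc1ccccc1 | intermediate
9 | allyl acetate | C=CCOC(C)=O | starting material
10 | 2-[2-lithio-7-methoxy-1-benzofuran-5-yl]-1,3-dioxolane | COc1cc(C2OCCO2)cc2cc([Li])oc12 | intermediate (not isolated)
11 | lithium [4-(benzyloxy)-3-methoxyphenyl][5-(1,3-dioxolan-2-yl)-7-methoxy-1-benzofuran-2-yl](pinacolato)borate | [Li+].COc1cc(C2OCCO2)cc2cc(oc12)[B-]1(OC(C)(C)C(C)(C)O1)c1ccc(OCc2ccccc2)c(OC)c1 | intermediate (not isolated)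
12 | 2-[(2S,3S)-3-allyl-2-[4-(benzyloxy)-3-methoxyphenyl]-5-(1,3-dioxolan-2-yl)-7-methoxy-2,3-dihydro-1-benzofuran-2-yl]-4,4,5,5-tetramethyl-1,3,2-dioxaborolane (aryl trans to allyl, boron cis to allyl) | COc1cc([C@@]2(B4OC(C)(C)C(C)(C)O4)Oc3c(OC)cc(C4OCCO4)cc3[C@@H]2CC=C)ccc1OCc1ccccc1 | intermediate
13 | (2S,3S)-3-allyl-2-[4-(benzyloxy)-3-methoxyphenyl]-5-(1,3-dioxolan-2-yl)-7-methoxy-2,3-dihydro-1-benzofuran (trans) | COc1cc([C@H]2Oc3c(OC)cc(C4OCCO4)cc3[C@@H]2CC=C)ccc1OCc1ccccc1 | intermediate
14 | (2S,3S)-2-[4-(benzyloxy)-3-methoxyphenyl]-5-(1,3-dioxolan-2-yl)-7-methoxy-3-[(E)-prop-1-en-1-yl]-2,3-dihydro-1-benzofuran | COc1cc([C@H]2Oc3c(OC)cc(C4OCCO4)cc3[C@@H]2/C=C/C)ccc1OCc1ccccc1 | intermediate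
15 | (2S,3S)-2-[4-(benzyloxy)-3-methoxyphenyl]-5-(1,3-dioxolan-2-yl)-7-methoxy-2,3-dihydro-1-benzofuran-3-carbaldehyde | COc1cc([C@H]2Oc3c(OC)cc(C4OCCO4)cc3[C@@H]2C=O)ccc1OCc1ccccc1 | intermediate (not isolated)
16 | [(2S,3R)-2-[4-(benzyloxy)-3-methoxyphenyl]-5-(1,3-dioxolan-2-yl)-7-methoxy-2,3-dihydro-1-benzofuran-3-yl]methanol | COc1cc([C@H]2Oc3c(OC)cc(C4OCCO4)cc3[C@@H]2CO)ccc1OCc1ccccc1 | intermediate
17 | [(2S,3R)-2-[4-(benzyloxy)-3-methoxyphenyl]-5-(1,3-dioxolan-2-yl)-7-methoxy-2,3-dihydro-1-benzofuran-3-yl]methyl acetate | COc1cc([C@H]2Oc3c(OC)cc(C4OCCO4)cc3[C@@H]2COC(C)=O)ccc1OCc1ccccc1 | intermediate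
18 | [(2S,3R)-2-[4-(benzyloxy)-3-methoxyphenyl]-5-formyl-7-methoxy-2,3-dihydro-1-benzofuran-3-yl]methyl acetate | COc1cc([C@H]2Oc3c(OC)cc(C=O)cc3[C@@H]2COC(C)=O)ccc1OCc1ccccc1 | intermediate
19 | [4-(benzyloxy)-3-methoxyphenyl]acetic acid | COc1cc(CC(=O)O)ccc1OCc1ccccc1 | starting material
20 | (S)-4-benzyl-1,3-oxazolidin-2-one | O=C1N[C@@H](Cc2ccccc2)CO1 | starting material
21 | [4-(benzyloxy)-3-methoxyphenyl]acetic pivalic anhydride | COc1cc(CC(=O)OC(=O)C(C)(C)C)ccc1OCc1ccccc1 | intermediate (not isolated)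
22 | (4S)-4-benzyl-3-{[4-(benzyloxy)-3-methoxyphenyl]acetyl}-1,3-oxazolidin-2-one | COc1cc(CC(=O)N2[C@@H](Cc3ccccc3)COC2=O)ccc1OCc1ccccc1 | intermediate
23 | dibutylboron (Z)-enolate of 22 | COc1cc(/C=C(\OB(CCCC)CCCC)N2[C@@H](Cc3ccccc3)COC2=O)ccc1OCc1ccccc1 | intermediate (not isolated)
24 | [(2S,3R)-5-{(1S,2S)-3-[(4S)-4-benzyl-2-oxo-1,3-oxazolidin-3-yl]-2-[4-(benzyloxy)-3-methoxyphenyl]-1-hydroxy-3-oxopropyl}-2-[4-(benzyloxy)-3-methoxyphenyl]-7-methoxy-2,3-dihydro-1-benzofuran-3-yl]methyl acetate | COc1cc([C@H]2Oc3c(OC)cc([C@@H](O)[C@@H](C(=O)N4[C@@H](Cc5ccccc5)COC4=O)c4ccc(OCc5ccccc5)c(OC)c4)cc3[C@@H]2COC(C)=O)ccc1OCc1ccccc1 | intermediate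
25 | (1S,2R)-2-[4-(benzyloxy)-3-methoxyphenyl]-1-[(2S,3R)-2-[4-(benzyloxy)-3-methoxyphenyl]-3-(hydroxymethyl)-7-methoxy-2,3-dihydro-1-benzofuran-5-yl]propane-1,3-diol | COc1cc([C@H]2Oc3c(OC)cc([C@@H](O)[C@@H](CO)c4ccc(OCc5ccccc5)c(OC)c4)cc3[C@@H]2CO)ccc1OCc1ccccc1 | intermediate
26 | (1S,2R)-2-(4-hydroxy-3-methoxyphenyl)-1-[(2S,3R)-2-(4-hydroxy-3-methoxyphenyl)-3-(hydroxymethyl)-7-methoxy-2,3-dihydro-1-benzofuran-5-yl]propane-1,3-diol (CNP0294468.1) | COc1cc([C@H]2Oc3c(OC)cc([C@@H](O)[C@@H](CO)c4ccc(O)c(OC)c4)cc3[C@@H]2CO)ccc1O | target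

Total step count: 14.
Longest linear sequence: 12 steps (steps 1–3, 5–10 and 12–14, from 5-iodovanillin).

Steps most likely to fail

1. Step 5 (Proposed new method).
- What may go wrong: the boronate complex may hand an aryl or benzofuranyl group directly to palladium (plain allyl–aryl coupling). The furan may open instead of undergoing C3 allylation with 1,2-shift. Face selection at C3 may be poor on the weaker oxygen π-donor.
- Fallback, known chemistry, setting out from 1 and returning at 16 (it replaces steps 1–8): O-alkylation of 1 with 4-(benzyloxy)-3-methoxybenzyl chloride (K2CO3, DMF) gives 4-{[4-(benzyloxy)-3-methoxybenzyl]oxy}-3-iodo-5-methoxybenzaldehyde F1. Acetalisation (ethylene glycol, p-TsOH, toluene, reflux) gives 2-(4-{[4-(benzyloxy)-3-methoxybenzyl]oxy}-3-iodo-5-methoxyphenyl)-1,3-dioxolane F2. Palladium-catalysed coupling of the aryl iodide with the Reformatsky reagent BrZnCH2CO2Me (Pd(PPh3)4, THF, 60 °C) gives the methyl arylacetate F3. Diazo transfer (p-acetamidobenzenesulfonyl azide, DBU, MeCN) gives the methyl aryldiazoacetate F4. Enantioselective intramolecular C–H insertion of the rhodium carbenoid into the benzylic ether C–H bond, with dirhodium tetrakis[N-phthaloyl-tert-leucinate] Rh2(PTTL)4 in the enantiomeric form that sets 2S (toluene, −60 °C), closes the five-membered ring and gives the cis methyl 2,3-dihydrobenzofuran-3-carboxylate F5. NaOMe in MeOH epimerises C3 to the trans methyl ester F6. LiAlH4 (THF, 0 °C) reduces the ester to alcohol 16.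

2. Step 6.
- What may go wrong: C–B cleavage of the hindered, electron-rich tertiary α-oxy boronic ester may be slow, or protonation may lose stereochemical fidelity at C2.
- Fallback, setting out from 12 and returning at 13: oxidation of the C–B bond (NaBO3·4H2O, THF/H2O, 0 °C) gives the C2 lactol, which opens to the keto-phenol (2S)-1-[4-(benzyloxy)-3-methoxyphenyl]-2-[5-(1,3-dioxolan-2-yl)-2-hydroxy-3-methoxyphenyl]pent-4-en-1-one F7. NaBH4 (MeOH, 0 °C) gives the benzylic alcohol (2S)-1-[4-(benzyloxy)-3-methoxyphenyl]-2-[5-(1,3-dioxolan-2-yl)-2-hydroxy-3-methoxyphenyl]pent-4-en-1-ol F8, either carbinol epimer being usable. Acid-catalysed cyclodehydration (p-TsOH cat., CH2Cl2, 4 Å molecular sieves, 0 °C) through the para-alkoxybenzyl cation closes the ring by phenol attack anti to the allyl group and should give the trans compound 13. C3 is α to the ketone in F7, so the oxidation and reduction are run buffered and cold.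

3. Step 8.
- What may go wrong: ozone may over-oxidise the alkoxyarenes or benzyl ether, and the transient C3 aldehyde may epimerise or eliminate the phenoxide during work-up.
- Fallback, setting out from 14 and returning at 16: dihydroxylation of the propenyl group (OsO4 cat., NMO, acetone/H2O) gives 1-[(2S,3R)-2-[4-(benzyloxy)-3-methoxyphenyl]-5-(1,3-dioxolan-2-yl)-7-methoxy-2,3-dihydro-1-benzofuran-3-yl]propane-1,2-diol F9. NaIO4 (THF/pH 7 buffer, 0 °C) cleaves the diol to aldehyde 15, which is reduced at once with NaBH4 to 16.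

Further compounds
F1 | step 5 | 4-{[4-(benzyloxy)-3-methoxybenzyl]oxy}-3-iodo-5-methoxybenzaldehyde | COc1cc(C=O)cc(I)c1OCc1ccc(OCc2ccccc2)c(OC)c1
F2 | step 5 | 2-(4-{[4-(benzyloxy)-3-methoxybenzyl]oxy}-3-iodo-5-methoxyphenyl)-1,3-dioxolane | COc1cc(C2OCCO2)cc(I)c1OCc1ccc(OCc2ccccc2)c(OC)c1
F3 | step 5 | methyl 2-(2-{[4-(benzyloxy)-3-methoxybenzyl]oxy}-5-(1,3-dioxolan-2-yl)-3-methoxyphenyl)acetate | COC(=O)Cc1cc(C2OCCO2)cc(OC)c1OCc1ccc(OCc2ccccc2)c(OC)c1
F4 | step 5 | methyl 2-diazo-2-(2-{[4-(benzyloxy)-3-methoxybenzyl]oxy}-5-(1,3-dioxolan-2-yl)-3-methoxyphenyl)acetate | COC(=O)C(=[N+]=[N-])c1cc(C2OCCO2)cc(OC)c1OCc1ccc(OCc2ccccc2)c(OC)c1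
F5 | step 5 | methyl (2S,3R)-2-[4-(benzyloxy)-3-methoxyphenyl]-5-(1,3-dioxolan-2-yl)-7-methoxy-2,3-dihydro-1-benzofuran-3-carboxylate (cis) | COc1cc([C@H]2Oc3c(OC)cc(C4OCCO4)cc3[C@H]2C(=O)OC)ccc1OCc1ccccc1
F6 | step 5 | methyl (2S,3S)-2-[4-(benzyloxy)-3-methoxyphenyl]-5-(1,3-dioxolan-2-yl)-7-methoxy-2,3-dihydro-1-benzofuran-3-carboxylate (trans) | COc1cc([C@H]2Oc3c(OC)cc(C4OCCO4)cc3[C@@H]2C(=O)OC)ccc1OCc1ccccc1
F7 | step 6 | (2S)-1-[4-(benzyloxy)-3-methoxyphenyl]-2-[5-(1,3-dioxolan-2-yl)-2-hydroxy-3-methoxyphenyl]pent-4-en-1-one | COc1cc(C(=O)[C@@H](CC=C)c2cc(C3OCCO3)cc(OC)c2O)ccc1OCc1ccccc1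
F8 | step 6 | (2S)-1-[4-(benzyloxy)-3-methoxyphenyl]-2-[5-(1,3-dioxolan-2-yl)-2-hydroxy-3-methoxyphenyl]pent-4-en-1-ol (carbinol centre unspecified) | COc1cc(C(O)[C@@H](CC=C)c2cc(C3OCCO3)cc(OC)c2O)ccc1OCc1ccccc1
F9 | step 8 | 1-[(2S,3R)-2-[4-(benzyloxy)-3-methoxyphenyl]-5-(1,3-dioxolan-2-yl)-7-methoxy-2,3-dihydro-1-benzofuran-3-yl]propane-1,2-diol (diol centres unspecified) | COc1cc([C@H]2Oc3c(OC)cc(C4OCCO4)cc3[C@@H]2C(O)C(C)O)ccc1OCc1ccccc1
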